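**Retrosynthetic overview**

1. The target is (2S)-naringenin joined through C3' of its ring B to C6 of apigenin. The last skeletal bond is flavanone C2–C1', made by enantioselective conjugate addition of the ring-B arylboronic acid (already carrying the whole flavone) to 5,7-bis(benzyloxy)chromone; global debenzylation follows.
2. The strategy rests on flavone ring A, a resorcinol ring fused to the pyranone across C4a–C8a, with the biaryl carbon C6 lying between the oxygenated C5 and C7. C8 maps onto a pyranone 2-methyl carbon, C5 onto a pyranone 3-ester carbon, and C6–C7 onto the CH2–C=O of an arylacetate, so the crowded biaryl bond arrives ready-made.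
3. Key disconnection: C7–C8 and C5–C6 of flavone ring A, back to methyl 6-(4-benzyloxyphenyl)-2-methyl-4-oxo-4H-pyran-3-carboxylate and methyl (2-benzyloxy-5-bromophenyl)acetate. The bromine marks the later attachment point of the flavanone.
4. Ring order: flavone ring C (pyranone, from methyl acetoacetate and an arylpropiolyl chloride), then flavone ring A (benzannulation), then union with the separately made chromone, which becomes rings A and C of the flavanone.

Key step: step 7

Remark: the biaryl axis carries three ortho oxygen substituents and the target SMILES defines no axial configuration; slowly interconverting rotamers of the benzylated intermediates are expected to converge at the target.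

Assumption: the (R)-enantiomer of the pyridinooxazoline ligand is taken to give the 2S flavanone, by analogy with its sense of addition to cyclic enones; a trial with 4-benzyloxyphenylboronic acid would settle this, and the (S)-ligand would be used if the sense is reversed.

**Route**

Step 1
Reactants: 1 1-benzyloxy-4-ethynylbenzene
Product: 2 3-[4-(benzyloxy)phenyl]prop-2-ynoic acid
Conditions: n-BuLi, THF, −78 °C; CO2 (g), −78 °C → rt; 1 M HCl
Reagents that add atoms: carbon dioxide, O=C=O
Why: Deprotonation of the terminal alkyne and carboxylation of the lithium acetylide is the standard route to arylpropiolic acids, and the aryl benzyl ether is inert to it.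

Step 2
Reactants: 2 3-[4-(benzyloxy)phenyl]prop-2-ynoic acid; 3 methyl acetoacetate
Product: 5 methyl 2-acetyl-5-[4-(benzyloxy)phenyl]-3-oxopent-4-ynoate, via 3-[4-(benzyloxy)phenyl]prop-2-ynoyl chloride 4 (not isolated)
Conditions: (COCl)2, cat. DMF, CH2Cl2, 0 °C → rt, evaporate; then 3, MgCl2, pyridine, CH2Cl2, 0 °C → rt
Reagents that add atoms: none
Why: Oxalyl chloride with catalytic DMF gives the acid chloride without touching the alkyne, and the magnesium chelate of methyl acetoacetate (soft enolisation with MgCl2 and pyridine) is acylated on carbon, not oxygen, to give the triacylmethane, which is held as its enol.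

Step 3
Reactants: 5 methyl 2-acetyl-5-[4-(benzyloxy)phenyl]-3-oxopent-4-ynoate
Product: 6 methyl 6-(4-benzyloxyphenyl)-2-methyl-4-oxo-4H-pyran-3-carboxylate
Conditions: TsOH·H2O (10 mol%), toluene, 80 °C
Reagents that add atoms: none
Why: Acid-catalysed 6-endo-dig oxa-Michael addition of the acetyl enol oxygen to the β-carbon of the ynone should give the conjugated 4-pyranone, the same closure by which 2-hydroxyaryl ynones give flavones, and the ketone enol is a better nucleophile than the ester carbonyl, so the methyl ester stays on C3.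

Step 4
Reactants: 7 2-hydroxyphenylacetic acid
Product: 8 methyl 2-(2-hydroxyphenyl)acetate
Conditions: MeOH, cat. H2SO4, reflux
Reagents that add atoms: methanol, CO
Why: Fischer esterification in excess methanol converts the acid to the methyl ester and leaves the phenol free.

Step 5
Reactants: 8 methyl 2-(2-hydroxyphenyl)acetate
Product: 9 methyl 2-(5-bromo-2-hydroxyphenyl)acetate
Conditions: NBS (1.0 equiv), MeCN, 0 °C → rt
Reagents that add atoms: N-bromosuccinimide, O=C1CCC(=O)N1Br
Why: Electrophilic aromatic bromination is directed by the hydroxyl group to its para position (C5), the less hindered of the two activated sites, and NBS in MeCN favours para-bromination of phenols.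

Step 6
Reactants: 9 methyl 2-(5-bromo-2-hydroxyphenyl)acetate
Product: 10 methyl 2-(2-benzyloxy-5-bromophenyl)acetate
Conditions: BnBr, K2CO3, acetone, reflux
Reagents that add atoms: benzyl bromide, BrCc1ccccc1
Why: Williamson etherification of the phenoxide is fast with benzyl bromide, and carbonate is too weak a base to enolise the ester.

Step 7
Reactants: 6 methyl 6-(4-benzyloxyphenyl)-2-methyl-4-oxo-4H-pyran-3-carboxylate; 10 methyl 2-(2-benzyloxy-5-bromophenyl)acetate
Product: 12 6-(2-benzyloxy-5-bromophenyl)-2-(4-benzyloxyphenyl)-5,7-dihydroxy-4H-chromen-4-one, via 2-(2-oxo-3-arylpropyl)pyranone ester 11 (not isolated)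
Conditions: LiN(SiMe3)2 (1.1 equiv), THF, −78 °C; add 10 (1.2 equiv), −78 → −20 °C; LiN(SiMe3)2 (3 equiv) added slowly, −20 °C → rt; 1 M HCl
Reagents that add atoms: none
Why: Proposed new method: the 2-methyl group of 6 is a vinylogous methyl ketone that is also γ to the C3 ester, so LiN(SiMe3)2 should give a lithium dienolate whose CH2 terminus attacks the ester carbonyl of 10 (vinylogous Claisen acylation, flavone C7–C8) to give ketone 11, and further base should then remove a benzylic proton of 11 so that this carbon attacks the neighbouring pyranone ester (Dieckmann condensation, 6-exo-trig, flavone C5–C6), after which loss of methoxide and two enolisations aromatise ring A. The closest known reactions are the γ-acylation of lithiated 2-methyl-4-pyranones and the Claisen–Dieckmann benzannulation of ortho-toluate anions with esters to 1,3-dihydroxynaphthalenes; their union on a pyranone ester has not been shown. No stereocentre is formed. The C6 (not C8) position of the aryl group is fixed by the substrate, because the pyran oxygen already sits on C8a and the aryl-bearing carbon can reach only the ester carbon. The step needs acylation of the dienolate to outrun enolisation and self-condensation of 10: the doubly activated methyl group of 6 is expected to be more acidic than the arylacetate CH2, so with one equivalent of base the dienolate and neutral 10 coexist, and the rest of the base is added only after the Claisen stage, where it first regenerates dienolate from the 6 that was protonated by acidic 11. Closure through the enolate oxygen to an enol lactone is reversible in the presence of the methoxide formed, whereas closure through carbon is drawn on by aromatisation.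

Step 8
Reactants: 12 6-(2-benzyloxy-5-bromophenyl)-2-(4-benzyloxyphenyl)-5,7-dihydroxy-4H-chromen-4-one
Product: 13 5,7-bis(benzyloxy)-6-(2-benzyloxy-5-bromophenyl)-2-(4-benzyloxyphenyl)-4H-chromen-4-one
Conditions: BnBr (3 equiv), Cs2CO3, cat. Bu4NI, DMF, 60 °C
Reagents that add atoms: benzyl bromide, BrCc1ccccc1
Why: Williamson etherification, in which the C7 phenol reacts readily and the chelated, flanked C5 phenol is forced through by the soluble caesium phenoxide, excess benzyl bromide and heat.

Step 9
Reactants: 13 5,7-bis(benzyloxy)-6-(2-benzyloxy-5-bromophenyl)-2-(4-benzyloxyphenyl)-4H-chromen-4-one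
Product: 14 5,7-bis(benzyloxy)-2-(4-benzyloxyphenyl)-6-[2-benzyloxy-5-(4,4,5,5-tetramethyl-1,3,2-dioxaborolan-2-yl)phenyl]-4H-chromen-4-one
Conditions: B2pin2, PdCl2(dppf) (5 mol%), KOAc, 1,4-dioxane, 90 °C
Reagents that add atoms: bis(pinacolato)diboron, CC1(C)OB(OC1(C)C)B1OC(C)(C)C(C)(C)O1
Why: Miyaura borylation, in which zerovalent palladium inserts into the only C–Br bond (unhindered, meta to the biaryl) and acetate-assisted transmetallation delivers boron, while KOAc is too weak a base to cause Suzuki homocoupling.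

Step 10
Reactants: 14 5,7-bis(benzyloxy)-2-(4-benzyloxyphenyl)-6-[2-benzyloxy-5-(4,4,5,5-tetramethyl-1,3,2-dioxaborolan-2-yl)phenyl]-4H-chromen-4-one
Product: 15 {4-(benzyloxy)-3-[5,7-bis(benzyloxy)-2-(4-benzyloxyphenyl)-4-oxo-4H-chromen-6-yl]phenyl}boronic acid
Conditions: NaIO4, NH4OAc, acetone/H2O, rt
Reagents that add atoms: water, O
Why: Periodate cleaves the pinacol released in the hydrolysis equilibrium of the boronate (Malaprade glycol cleavage), which drives the ester to the free boronic acid under buffered, near-neutral conditions.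

Step 11
Reactants: 16 2,4,6-trihydroxyacetophenone
Product: 17 1-[2,4-bis(benzyloxy)-6-hydroxyphenyl]ethan-1-one
Conditions: BnBr (2.1 equiv), K2CO3, DMF, rt
Reagents that add atoms: benzyl bromide, BrCc1ccccc1
Why: Williamson etherification stops at the dibenzyl ether because the last ortho hydroxyl is hydrogen-bonded to the acetyl carbonyl and far less nucleophilic.

Step 12
Reactants: 17 1-[2,4-bis(benzyloxy)-6-hydroxyphenyl]ethan-1-one
Product: 19 5,7-bis(benzyloxy)-4H-chromen-4-one, via dimethylamino enone 18 (not isolated)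
Conditions: Me2NCH(OMe)2, toluene, 100 °C; then 2 M HCl, CH2Cl2, 40 °C
Reagents that add atoms: N,N-dimethylformamide dimethyl acetal, COC(OC)N(C)C
Why: Condensation of the methyl ketone with the amide acetal gives the β-dimethylamino enone, and acid then promotes addition of the ortho phenol to its β-carbon and loss of dimethylamine (addition–elimination) to close the chromone.

Step 13
Reactants: 15 {4-(benzyloxy)-3-[5,7-bis(benzyloxy)-2-(4-benzyloxyphenyl)-4-oxo-4H-chromen-6-yl]phenyl}boronic acid; 19 5,7-bis(benzyloxy)-4H-chromen-4-one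
Product: 20 (2S)-5,7-bis(benzyloxy)-2-{4-(benzyloxy)-3-[5,7-bis(benzyloxy)-2-(4-benzyloxyphenyl)-4-oxo-4H-chromen-6-yl]phenyl}-2,3-dihydro-4H-chromen-4-one
Conditions: Pd(OCOCF3)2 (10 mol%), (R)-4-tert-butyl-2-(pyridin-2-yl)-4,5-dihydrooxazole (12 mol%), NH4PF6 (30 mol%), H2O (5 equiv), ClCH2CH2Cl, 60 °C; 19 in excess
Reagents that add atoms: none
Why: Enantioselective conjugate addition of an arylboronic acid to a chromone under cationic divalent palladium–pyridinooxazoline catalysis, in which transmetallation gives an aryl–palladium species that inserts the chromone C2=C3 bond on the face left open by the tert-butyl group of the ligand and water protonates the palladium enolate, so C2 is set as S by catalyst control while the 2-aryl-substituted flavone enone is too hindered to compete.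

Step 14
Reactants: 20 (2S)-5,7-bis(benzyloxy)-2-{4-(benzyloxy)-3-[5,7-bis(benzyloxy)-2-(4-benzyloxyphenyl)-4-oxo-4H-chromen-6-yl]phenyl}-2,3-dihydro-4H-chromen-4-one
Product: 21 (2S)-5,7-dihydroxy-2-{3-[5,7-dihydroxy-2-(4-hydroxyphenyl)-4-oxo-4H-chromen-6-yl]-4-hydroxyphenyl}-2,3-dihydro-4H-chromen-4-one
Conditions: H2 (1 atm), 10% Pd/C, THF/MeOH, rt, stopped on completion
Reagents that add atoms: none
Why: Hydrogenolysis of the six aryl benzyl ethers is neutral, so the C2 stereocentre cannot racemise through ring-opening to the chalcone, and at ambient pressure the flavone C2=C3 bond and both carbonyl groups should be left intact.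

**Compound list**

1 | 1-benzyloxy-4-ethynylbenzene | C#Cc1ccc(OCc2ccccc2)cc1 | starting material
2 | 3-[4-(benzyloxy)phenyl]prop-2-ynoic acid | OC(=O)C#Cc1ccc(OCc2ccccc2)cc1 | intermediate
3 | methyl acetoacetate | COC(=O)CC(C)=O | starting material
4 | 3-[4-(benzyloxy)phenyl]prop-2-ynoyl chloride | ClC(=O)C#Cc1ccc(OCc2ccccc2)cc1 | intermediate
5 | methyl 2-acetyl-5-[4-(benzyloxy)phenyl]-3-oxopent-4-ynoate | COC(=O)C(C(C)=O)C(=O)C#Cc1ccc(OCc2ccccc2)cc1 | intermediate
6 | methyl 6-(4-benzyloxyphenyl)-2-methyl-4-oxo-4H-pyran-3-carboxylate | COC(=O)c1c(C)oc(-c2ccc(OCc3ccccc3)cc2)cc1=O | intermediate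
7 | 2-hydroxyphenylacetic acid | OC(=O)Cc1ccccc1O | starting material
8 | methyl 2-(2-hydroxyphenyl)acetate | COC(=O)Cc1ccccc1O | intermediate
9 | methyl 2-(5-bromo-2-hydroxyphenyl)acetate | COC(=O)Cc1cc(Br)ccc1O | intermediate
10 | methyl 2-(2-benzyloxy-5-bromophenyl)acetate | COC(=O)Cc1cc(Br)ccc1OCc1ccccc1 | intermediate
11 | methyl 6-(4-benzyloxyphenyl)-2-[3-(2-benzyloxy-5-bromophenyl)-2-oxopropyl]-4-oxo-4H-pyran-3-carboxylate | COC(=O)c1c(CC(=O)Cc2cc(Br)ccc2OCc2ccccc2)oc(-c2ccc(OCc3ccccc3)cc2)cc1=O | intermediate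
12 | 6-(2-benzyloxy-5-bromophenyl)-2-(4-benzyloxyphenyl)-5,7-dihydroxy-4H-chromen-4-one | O=c1cc(-c2ccc(OCc3ccccc3)cc2)oc2cc(O)c(-c3cc(Br)ccc3OCc3ccccc3)c(O)c12 | intermediate
13 | 5,7-bis(benzyloxy)-6-(2-benzyloxy-5-bromophenyl)-2-(4-benzyloxyphenyl)-4H-chromen-4-one | O=c1cc(-c2ccc(OCc3ccccc3)cc2)oc2cc(OCc3ccccc3)c(-c3cc(Br)ccc3OCc3ccccc3)c(OCc3ccccc3)c12 | intermediate
14 | 5,7-bis(benzyloxy)-2-(4-benzyloxyphenyl)-6-[2-benzyloxy-5-(4,4,5,5-tetramethyl-1,3,2-dioxaborolan-2-yl)phenyl]-4H-chromen-4-one | O=c1cc(-c2ccc(OCc3ccccc3)cc2)oc2cc(OCc3ccccc3)c(-c3cc(B4OC(C)(C)C(C)(C)O4)ccc3OCc3ccccc3)c(OCc3ccccc3)c12 | intermediate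
15 | {4-(benzyloxy)-3-[5,7-bis(benzyloxy)-2-(4-benzyloxyphenyl)-4-oxo-4H-chromen-6-yl]phenyl}boronic acid | O=c1cc(-c2ccc(OCc3ccccc3)cc2)oc2cc(OCc3ccccc3)c(-c3cc(B(O)O)ccc3OCc3ccccc3)c(OCc3ccccc3)c12 | intermediate
16 | 2,4,6-trihydroxyacetophenone | CC(=O)c1c(O)cc(O)cc1O | starting material
17 | 1-[2,4-bis(benzyloxy)-6-hydroxyphenyl]ethan-1-one | CC(=O)c1c(O)cc(OCc2ccccc2)cc1OCc1ccccc1 | intermediate
18 | (E)-1-[2,4-bis(benzyloxy)-6-hydroxyphenyl]-3-(dimethylamino)prop-2-en-1-one | CN(C)/C=C/C(=O)c1c(O)cc(OCc2ccccc2)cc1OCc1ccccc1 | intermediate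
19 | 5,7-bis(benzyloxy)-4H-chromen-4-one | O=c1ccoc2cc(OCc3ccccc3)cc(OCc3ccccc3)c12 | intermediate
20 | (2S)-5,7-bis(benzyloxy)-2-{4-(benzyloxy)-3-[5,7-bis(benzyloxy)-2-(4-benzyloxyphenyl)-4-oxo-4H-chromen-6-yl]phenyl}-2,3-dihydro-4H-chromen-4-one | O=C1C[C@@H](c2ccc(OCc3ccccc3)c(-c3c(OCc4ccccc4)cc4oc(-c5ccc(OCc6ccccc6)cc5)cc(=O)c4c3OCc3ccccc3)c2)Oc2cc(OCc3ccccc3)cc(OCc3ccccc3)c21 | intermediate
21 | (2S)-5,7-dihydroxy-2-{3-[5,7-dihydroxy-2-(4-hydroxyphenyl)-4-oxo-4H-chromen-6-yl]-4-hydroxyphenyl}-2,3-dihydro-4H-chromen-4-one | O=C1C[C@@H](c2ccc(O)c(-c3c(O)cc4oc(-c5ccc(O)cc5)cc(=O)c4c3O)c2)Oc2cc(O)cc(O)c21 | target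

**Totals**

Total step count: 14.
Longest linear sequence: 9 steps (steps 1, 2, 3, 7, 8, 9, 10, 13, 14; the arm through steps 4, 5, 6 is equally long).

**Steps most likely to fail**

1. Step 7 (proposed new method). What may go wrong:
- Proton transfer from the arylacetate to the dienolate, followed by self-condensation of the ester.
- Conjugate addition of an enolate to pyranone that is not deprotonated.
- Stalling at the enolate of ketone 11 without ring closure.

Fallback with known chemistry, giving up the built-in regiocontrol and making the biaryl bond by coupling on a preformed flavone; it sets out from 17 and comes back at 14: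
- Claisen–Schmidt condensation of 17 with 4-benzyloxybenzaldehyde (KOH, EtOH, rt) would give (E)-1-[2,4-bis(benzyloxy)-6-hydroxyphenyl]-3-[4-(benzyloxy)phenyl]prop-2-en-1-one F1.
- Oxidative cyclisation (cat. I2, DMSO, 120 °C) would give 5,7-bis(benzyloxy)-2-(4-benzyloxyphenyl)-4H-chromen-4-one F2.
- Iodination with benzyltrimethylammonium dichloroiodate and CaCO3 in CH2Cl2/MeOH, a reagent that goes to C6 of 5,7-dialkoxyflavones, would give 5,7-bis(benzyloxy)-2-(4-benzyloxyphenyl)-6-iodo-4H-chromen-4-one F3. The 6- versus 8-position would be checked before going on.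
- Suzuki–Miyaura coupling with commercial (2-benzyloxy-5-chlorophenyl)boronic acid (Pd(PPh3)4, K3PO4, DME/H2O, 85 °C, a catalyst that leaves the aryl chloride alone) would give 5,7-bis(benzyloxy)-6-(2-benzyloxy-5-chlorophenyl)-2-(4-benzyloxyphenyl)-4H-chromen-4-one F4.
- Miyaura borylation of the aryl chloride (Pd2(dba)3, XPhos, B2pin2, KOAc, 1,4-dioxane, 100 °C) would give 14.

2. Step 13. What may go wrong:
- Slow insertion of the electron-rich, peri-alkoxylated chromone, so that protodeboronation of the electron-rich arylboronic acid outruns addition.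
- Insufficient facial selectivity.

Fallback that forms the C2–O bond instead of the C2–aryl bond; it sets out from 13 and comes back at 20:
- Reductive carbonylation of 13 (Pd(OAc)2, PAd2(n-Bu), TMEDA, CO/H2, toluene, 100 °C) would give 4-(benzyloxy)-3-[5,7-bis(benzyloxy)-2-(4-benzyloxyphenyl)-4-oxo-4H-chromen-6-yl]benzaldehyde F5.
- Claisen–Schmidt condensation with 17 (KOH, EtOH/THF, rt) would give (E)-1-[2,4-bis(benzyloxy)-6-hydroxyphenyl]-3-{4-(benzyloxy)-3-[5,7-bis(benzyloxy)-2-(4-benzyloxyphenyl)-4-oxo-4H-chromen-6-yl]phenyl}prop-2-en-1-one F6.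
- Oxa-Michael ring closure (NaOAc, EtOH, reflux) would give racemic 5,7-bis(benzyloxy)-2-{4-(benzyloxy)-3-[5,7-bis(benzyloxy)-2-(4-benzyloxyphenyl)-4-oxo-4H-chromen-6-yl]phenyl}-2,3-dihydro-4H-chromen-4-one F7.
- Separation of the enantiomers by preparative HPLC on a chiral stationary phase would give 20.

3. Step 3. What may go wrong:
- Closure through the wrong atom: 5-exo attack giving a benzylidenefuranone.
- Participation of the ester carbonyl, giving a 2-pyranone.

Fallback that replaces alkyne hydroalkoxylation by addition–elimination; it sets out from 5 and comes back at 6: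
- Conjugate addition of diethylamine to the ynone (EtOH, rt) would give methyl 2-acetyl-5-[4-(benzyloxy)phenyl]-5-(diethylamino)-3-oxopent-4-enoate F8 (E/Z mixture).
- AcOH at 60 °C would then let the acetyl enol oxygen displace the amine at the amine-bearing carbon, the only electrophilic site left, to give 6.

**Further compounds**

F1 | step 7 | (E)-1-[2,4-bis(benzyloxy)-6-hydroxyphenyl]-3-[4-(benzyloxy)phenyl]prop-2-en-1-one | O=C(/C=C/c1ccc(OCc2ccccc2)cc1)c1c(O)cc(OCc2ccccc2)cc1OCc1ccccc1
F2 | step 7 | 5,7-bis(benzyloxy)-2-(4-benzyloxyphenyl)-4H-chromen-4-one | O=c1cc(-c2ccc(OCc3ccccc3)cc2)oc2cc(OCc3ccccc3)cc(OCc3ccccc3)c12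
F3 | step 7 | 5,7-bis(benzyloxy)-2-(4-benzyloxyphenyl)-6-iodo-4H-chromen-4-one | O=c1cc(-c2ccc(OCc3ccccc3)cc2)oc2cc(OCc3ccccc3)c(I)c(OCc3ccccc3)c12
F4 | step 7 | 5,7-bis(benzyloxy)-6-(2-benzyloxy-5-chlorophenyl)-2-(4-benzyloxyphenyl)-4H-chromen-4-one | O=c1cc(-c2ccc(OCc3ccccc3)cc2)oc2cc(OCc3ccccc3)c(-c3cc(Cl)ccc3OCc3ccccc3)c(OCc3ccccc3)c12
F5 | step 13 | 4-(benzyloxy)-3-[5,7-bis(benzyloxy)-2-(4-benzyloxyphenyl)-4-oxo-4H-chromen-6-yl]benzaldehyde | O=Cc1ccc(OCc2ccccc2)c(-c2c(OCc3ccccc3)cc3oc(-c4ccc(OCc5ccccc5)cc4)cc(=O)c3c2OCc2ccccc2)c1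
F6 | step 13 | (E)-1-[2,4-bis(benzyloxy)-6-hydroxyphenyl]-3-{4-(benzyloxy)-3-[5,7-bis(benzyloxy)-2-(4-benzyloxyphenyl)-4-oxo-4H-chromen-6-yl]phenyl}prop-2-en-1-one | O=C(/C=C/c1ccc(OCc2ccccc2)c(-c2c(OCc3ccccc3)cc3oc(-c4ccc(OCc5ccccc5)cc4)cc(=O)c3c2OCc2ccccc2)c1)c1c(O)cc(OCc2ccccc2)cc1OCc1ccccc1
F7 | step 13 | racemic 5,7-bis(benzyloxy)-2-{4-(benzyloxy)-3-[5,7-bis(benzyloxy)-2-(4-benzyloxyphenyl)-4-oxo-4H-chromen-6-yl]phenyl}-2,3-dihydro-4H-chromen-4-one | O=C1CC(c2ccc(OCc3ccccc3)c(-c3c(OCc4ccccc4)cc4oc(-c5ccc(OCc6ccccc6)cc5)cc(=O)c4c3OCc3ccccc3)c2)Oc2cc(OCc3ccccc3)cc(OCc3ccccc3)c21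
F8 | step 3 | methyl 2-acetyl-5-[4-(benzyloxy)phenyl]-5-(diethylamino)-3-oxopent-4-enoate | COC(=O)C(C(C)=O)C(=O)C=C(N(CC)CC)c1ccc(OCc2ccccc2)cc1
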